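**Retrosynthetic overview**

1. Locants: ring A has butanoyl on C1, OH on C2, CH3 on C3, OCH3 on C4, the bridge CH2 on C5 (bound to C1 of ring B) and OH on C6; ring B has CH2 on C1, OH on C2, CH2 on C3 (bound to C1 of ring C), OH on C4, acetyl on C5 and OH on C6; ring C has the bridge CH2 on C1, OH on C2, CH3 on C3, OCH3 on C4, butanoyl on C5 and OH on C6.
2. The strategy rests on the C2(OH)–C3(CH3)–C4(OCH3) run of each outer ring, which is a ketene carbonyl joined to the polarised two-carbon unit of 1-methoxypropyne. The two outer rings are regioisomers: the bridge CH2 sits on C5 of ring A (next to OCH3) but on C1 of ring C (between two OH groups), and butanoyl sits on C1 of ring A but on C5 of ring C.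
3. Key disconnection: a twofold cyclobutenone/1-methoxypropyne benzannulation forms the C2–C3 and C4–C5 bonds of ring A and of ring C and closes both rings together, last, on a finished ring B. Ring A comes from a 3-benzyloxycyclobutenone bound to its bridge through cyclobutenone C2, ring C from the regioisomer bound through cyclobutenone C4.
4. Ring B is built first from 2,4,6-trihydroxybenzaldehyde and already carries its acetyl group and three benzyl ethers. The ring C arm: homoenolate Negishi coupling, then acyl chloride → ketene + benzyloxyacetylene. The ring A arm: benzylic chloride + alkynylzinc, then ketene.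
5. Benzyloxy (not ethoxy) on the cyclobutenones lets the C6 oxygen of ring C be freed beside the C4 methyl ether, both ortho to the C5 ketone. End game: benzylation, double Friedel–Crafts butyrylation at the only free positions (C1 of ring A, C5 of ring C), hydrogenolysis of seven benzyl ethers.

Key step: step 12

Remark: ketene for step 10 is taken as a gas stream from a laboratory generator (pyrolysis of acetone) and is counted as a reagent.
Remark: the cyclobutenone carbon that carries the arylmethyl group in 18, 21 and 22 is a stereocentre and forms racemic; it becomes an aromatic carbon in step 12, and the target has no stereocentre.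
Remark: intermediates 26–29 of step 12 are drawn with both arms at the same stage; the two arms pass through these stages independently.

**Route**

Step 1
Reactants: 1 2,4,6-trihydroxybenzaldehyde
Product: 2 3-acetyl-2,4,6-trihydroxybenzaldehyde
Conditions: AcCl, AlCl3, PhNO2, rt → 60 °C; ice/HCl
Reagents that add atoms: acetyl chloride, CC(Cl)=O
Why: Friedel–Crafts acylation of a formylphloroglucinol; the two free positions are equivalent and the product, now bearing two carbonyl groups, should resist a second acylation.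

Step 2
Reactants: 2 3-acetyl-2,4,6-trihydroxybenzaldehyde
Product: 3 3-acetyl-2,4,6-trihydroxy-5-iodobenzaldehyde
Conditions: NIS, DMF, 0 °C → rt
Reagents that add atoms: N-iodosuccinimide, O=C1CCC(=O)N1I
Why: electrophilic aromatic iodination of a phenol at its single free ring position, which also closes that position to C-benzylation in the next step.

Step 3
Reactants: 3 3-acetyl-2,4,6-trihydroxy-5-iodobenzaldehyde
Product: 4 3-acetyl-2,4,6-tris(benzyloxy)-5-iodobenzaldehyde
Conditions: BnBr, K2CO3, DMF, 50 °C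
Reagents that add atoms: benzyl bromide, BrCc1ccccc1
Why: Williamson ether synthesis on a ring with no C–H left, so O-alkylation should dominate and all acidic protons are removed before the organometallic steps.

Step 4
Reactants: 4 3-acetyl-2,4,6-tris(benzyloxy)-5-iodobenzaldehyde; 5 (3-ethoxy-3-oxopropyl)zinc bromide
Product: 6 ethyl 3-[3-acetyl-2,4,6-tris(benzyloxy)-5-formylphenyl]propanoate
Conditions: Pd(OAc)2 (cat.), SPhos (cat.), THF, rt → 50 °C
Reagents that add atoms: none
Why: Negishi coupling of an aryl iodide with a zinc homoenolate; alkylzinc halides leave aldehyde, ketone and ester untouched, and the biaryl phosphine copes with the two ortho benzyloxy groups.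

Step 5
Reactants: 6 ethyl 3-[3-acetyl-2,4,6-tris(benzyloxy)-5-formylphenyl]propanoate
Product: 8 3-[3-acetyl-2,4,6-tris(benzyloxy)-5-(hydroxymethyl)phenyl]propanoic acid, via hydroxy ester 7 (not isolated)
Conditions: NaBH4, THF/EtOH, 0 °C; then LiOH, H2O, rt; 1 M HCl to pH 4, 0 °C
Reagents that add atoms: lithium hydroxide, [Li+].[OH-]
Why: borohydride reduction of the aldehyde (the acetyl group, shielded by two ortho benzyloxy groups, should react far more slowly) followed by ester saponification in the same flask.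

Step 6
Reactants: 9 benzyl alcohol; 10 trichloroethylene
Product: 12 benzyl (E)-1,2-dichlorovinyl ether, via dichloroacetylene 11 (not isolated)
Conditions: KH, THF, 0 °C; then 10, −50 °C → rt
Reagents that add atoms: none
Why: elimination–addition route to 1,2-dichlorovinyl ethers, in which the potassium alkoxide adds to dichloroacetylene formed in the flask; anti addition of alkoxide and proton sets the E double bond.

Step 7
Reactants: 12 benzyl (E)-1,2-dichlorovinyl ether
Product: 15 benzyloxyacetylene, via benzyl chloroethynyl ether 13 (not isolated), via lithium benzyloxyacetylide 14 (not isolated)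
Conditions: n-BuLi (2.2 equiv), THF, −78 → −40 °C; H2O, −78 → 0 °C; dried (K2CO3) and kept as a cold solution
Reagents that add atoms: none
Why: β-elimination of HCl and chlorine–lithium exchange (the dichlorovinyl ether route to alkynyl ethers) give the lithium acetylide, and protonation frees the terminal ynol ether, which is kept cold because benzyl alkynyl ethers rearrange on warming.

Step 8
Reactants: 8 3-[3-acetyl-2,4,6-tris(benzyloxy)-5-(hydroxymethyl)phenyl]propanoic acid; 15 benzyloxyacetylene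
Product: 18 4-{[3-acetyl-2,4,6-tris(benzyloxy)-5-(chloromethyl)phenyl]methyl}-3-(benzyloxy)cyclobut-2-en-1-one (racemic), via acyl chloride 16 (not isolated), via ketene 17 (not isolated)
Conditions: (COCl)2, DMF (cat.), CH2Cl2, 0 °C → rt; evaporate; 15 (3 equiv), i-Pr2NEt (slow addition), CH2Cl2, 0 °C → rt
Reagents that add atoms: oxalyl chloride, O=C(Cl)C(Cl)=O
Why: oxalyl chloride turns the acid into its chloride and the electron-rich benzylic alcohol into the chloride, the hindered amine then gives the monosubstituted ketene, and its [2+2] cycloaddition with the ynol ether (CH terminus to the ketene carbonyl carbon) puts the side chain on the sp3 carbon C4 of a 3-alkoxycyclobutenone, whose new centre forms racemic.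

Step 9
Reactants: 18 4-{[3-acetyl-2,4,6-tris(benzyloxy)-5-(chloromethyl)phenyl]methyl}-3-(benzyloxy)cyclobut-2-en-1-one; 15 benzyloxyacetylene
Product: 21 4-({3-acetyl-2,4,6-tris(benzyloxy)-5-[3-(benzyloxy)prop-2-yn-1-yl]phenyl}methyl)-3-(benzyloxy)cyclobut-2-en-1-one (racemic), via (benzyloxyethynyl)magnesium bromide 19 (not isolated), via (benzyloxyethynyl)zinc bromide 20 (not isolated)
Conditions: 15 (slight excess over EtMgBr), EtMgBr, THF, 0 °C; ZnBr2, 0 °C; then 18, PdCl2(DPEphos) (cat.), THF, 0 °C → rt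
Reagents that add atoms: none
Why: ethylmagnesium bromide deprotonates the terminal ynol ether, ZnBr2 transmetalates the alkynylmagnesium bromide, and the alkynylzinc bromide couples with the benzylic chloride in a Negishi reaction under zerovalent palladium catalysis; the zinc acetylide should not touch cyclobutenone, ketone or benzyl ethers, and room temperature stays below the point where benzyl alkynyl ethers rearrange.

Step 10
Reactants: 21 4-({3-acetyl-2,4,6-tris(benzyloxy)-5-[3-(benzyloxy)prop-2-yn-1-yl]phenyl}methyl)-3-(benzyloxy)cyclobut-2-en-1-one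
Product: 22 1-[2,4,6-tris(benzyloxy)-3-{[2-(benzyloxy)-4-oxocyclobut-1-en-1-yl]methyl}-5-{[2-(benzyloxy)-4-oxocyclobut-2-en-1-yl]methyl}phenyl]ethan-1-one (racemic)
Conditions: ketene (gas, excess), CH2Cl2, 0 °C → rt
Reagents that add atoms: ketene, C=C=O
Why: [2+2] cycloaddition of ketene with an alkynyl ether; the nucleophilic β-carbon of the ynol ether attacks the ketene carbonyl carbon, which places the arylmethyl group on C2 and benzyloxy on C3 of the new cyclobutenone.

Step 11
Reactants: 23 chloroacetaldehyde dimethyl acetal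
Product: 25 1-methoxyprop-1-yne, via sodium methoxyacetylide 24 (not isolated)
Conditions: NaNH2 (3 equiv), liq. NH3, −33 °C; MeI, −70 → −33 °C; distil
Reagents that add atoms: iodomethane, CI
Why: twofold elimination of the chloroacetal by sodium amide to the sodium alkoxyacetylide and C-methylation in liquid ammonia, the standard route to 1-alkoxy-1-alkynes.

Step 12
Reactants: 22 1-[2,4,6-tris(benzyloxy)-3-{[2-(benzyloxy)-4-oxocyclobut-1-en-1-yl]methyl}-5-{[2-(benzyloxy)-4-oxocyclobut-2-en-1-yl]methyl}phenyl]ethan-1-one; 25 1-methoxyprop-1-yne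
Product: 30 1-[2,4,6-tris(benzyloxy)-3-{[6-(benzyloxy)-4-hydroxy-2-methoxy-3-methylphenyl]methyl}-5-{[6-(benzyloxy)-2-hydroxy-4-methoxy-3-methylphenyl]methyl}phenyl]ethan-1-one, via bis(vinylketene) 26 (not isolated), via bis(vinylcyclobutenone) 27 (not isolated), via bis(dienylketene) 28 (not isolated), via bis(cyclohexadienone) 29 (not isolated)
Conditions: 25 (5 equiv), toluene (0.02 M), sealed tube, 80 °C, then 110 °C
Reagents that add atoms: none
Why: Each cyclobutenone opens by 4π electrocyclic ring opening to a vinylketene (26), which adds 1-methoxypropyne in a [2+2] cycloaddition to a 4-vinylcyclobutenone (27); a second 4π opening gives the dienylketene (28), which closes by 6π electrocyclisation to a cyclohexa-2,4-dienone (29) that tautomerises to the phenol. This is the Danheiser benzannulation of cyclobutenones with alkoxyalkynes, run on both arms of one molecule. Ring A closes in the 6π step between the former ketene carbon (C2 of ring A) and the cyclobutenone CH2 (C1 of ring A) once its C2–C3 and C4–C5 bonds are in place; ring C closes the same way between its C2 and the arylmethyl-bearing carbon C1 once its C2–C3 and C4–C5 bonds have formed. No stereocentre is created, and the racemic centre of the 4-substituted cyclobutenone is lost on aromatisation. The selectivity needed is the orientation of the alkyne: its methyl-bearing carbon, the nucleophilic β-carbon of the ynol ether, bonds to the ketene carbonyl carbon, so OCH3 ends next to the carbon that stems from cyclobutenone C2 (the bridge carbon C5 in ring A, the free C5–H in ring C). Excess alkyne and high dilution should keep the two ketene arms from reacting with each other or with the phenols formed.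

Step 13
Reactants: 30 1-[2,4,6-tris(benzyloxy)-3-{[6-(benzyloxy)-4-hydroxy-2-methoxy-3-methylphenyl]methyl}-5-{[6-(benzyloxy)-2-hydroxy-4-methoxy-3-methylphenyl]methyl}phenyl]ethan-1-one
Product: 31 1-[2,4,6-tris(benzyloxy)-3-{[4,6-bis(benzyloxy)-2-methoxy-3-methylphenyl]methyl}-5-{[2,6-bis(benzyloxy)-4-methoxy-3-methylphenyl]methyl}phenyl]ethan-1-one
Conditions: BnBr, Cs2CO3, DMF, rt → 50 °C
Reagents that add atoms: benzyl bromide, BrCc1ccccc1
Why: Williamson etherification of the two phenols, which removes O-acylation as a competing path and leaves the C1–H of ring A and the C5–H of ring C as the only free positions on the three oxygenated rings.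

Step 14
Reactants: 31 1-[2,4,6-tris(benzyloxy)-3-{[4,6-bis(benzyloxy)-2-methoxy-3-methylphenyl]methyl}-5-{[2,6-bis(benzyloxy)-4-methoxy-3-methylphenyl]methyl}phenyl]ethan-1-one
Product: 32 1-[2,4,6-tris(benzyloxy)-3-{[4,6-bis(benzyloxy)-5-butanoyl-2-methoxy-3-methylphenyl]methyl}-5-{[2,6-bis(benzyloxy)-5-butanoyl-4-methoxy-3-methylphenyl]methyl}phenyl]ethan-1-one
Conditions: PrCO2H (4 equiv), (CF3CO)2O (4 equiv), H3PO4 (cat.), CH2Cl2, 0 °C → rt
Reagents that add atoms: butanoic acid, CCCC(O)=O
Why: Friedel–Crafts acylation by the mixed anhydride of butanoic and trifluoroacetic acid; C1 of ring A and C5 of ring C, each between two alkoxy groups, are the only unsubstituted carbons of the oxygenated rings, ring B is fully substituted and deactivated by its acetyl group, and no metal Lewis acid is present to cleave benzyl ethers.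

Step 15
Reactants: 32 1-[2,4,6-tris(benzyloxy)-3-{[4,6-bis(benzyloxy)-5-butanoyl-2-methoxy-3-methylphenyl]methyl}-5-{[2,6-bis(benzyloxy)-5-butanoyl-4-methoxy-3-methylphenyl]methyl}phenyl]ethan-1-one
Product: 33 CNP0184345.0, 1-[3-({3-acetyl-5-[(3-butanoyl-2,6-dihydroxy-4-methoxy-5-methylphenyl)methyl]-2,4,6-trihydroxyphenyl}methyl)-2,6-dihydroxy-4-methoxy-5-methylphenyl]butan-1-one
Conditions: H2 (1 atm), Pd/C, EtOAc/MeOH, rt
Reagents that add atoms: none
Why: hydrogenolysis of seven aryl benzyl ethers under neutral conditions; the two methyl ethers stay, and the three aryl ketones, each flanked by two ortho substituents, should be reduced far more slowly than the benzyl C–O bonds are cleaved.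

**Compound list**

1 | 2,4,6-trihydroxybenzaldehyde | O=Cc1c(O)cc(O)cc1O | starting material
2 | 3-acetyl-2,4,6-trihydroxybenzaldehyde | CC(=O)c1c(O)c(C=O)c(O)cc1O | intermediate
3 | 3-acetyl-2,4,6-trihydroxy-5-iodobenzaldehyde | CC(=O)c1c(O)c(C=O)c(O)c(I)c1O | intermediate
4 | 3-acetyl-2,4,6-tris(benzyloxy)-5-iodobenzaldehyde | CC(=O)c1c(OCc2ccccc2)c(C=O)c(OCc2ccccc2)c(I)c1OCc1ccccc1 | intermediate
5 | (3-ethoxy-3-oxopropyl)zinc bromide | CCOC(=O)CC[Zn]Br | starting material
6 | ethyl 3-[3-acetyl-2,4,6-tris(benzyloxy)-5-formylphenyl]propanoate | CC(=O)c1c(OCc2ccccc2)c(C=O)c(OCc2ccccc2)c(CCC(=O)OCC)c1OCc1ccccc1 | intermediate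
7 | ethyl 3-[3-acetyl-2,4,6-tris(benzyloxy)-5-(hydroxymethyl)phenyl]propanoate | CC(=O)c1c(OCc2ccccc2)c(CO)c(OCc2ccccc2)c(CCC(=O)OCC)c1OCc1ccccc1 | intermediate (not isolated)
8 | 3-[3-acetyl-2,4,6-tris(benzyloxy)-5-(hydroxymethyl)phenyl]propanoic acid | CC(=O)c1c(OCc2ccccc2)c(CO)c(OCc2ccccc2)c(CCC(=O)O)c1OCc1ccccc1 | intermediate
9 | benzyl alcohol | OCc1ccccc1 | starting material
10 | trichloroethylene | ClC=C(Cl)Cl | starting material
11 | dichloroacetylene | ClC#CCl | intermediate (not isolated)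
12 | benzyl (E)-1,2-dichlorovinyl ether | Cl/C=C(/Cl)OCc1ccccc1 | intermediate
13 | benzyl chloroethynyl ether | ClC#COCc1ccccc1 | intermediate (not isolated)
14 | lithium benzyloxyacetylide | [Li]C#COCc1ccccc1 | intermediate (not isolated)
15 | benzyloxyacetylene, [(ethynyloxy)methyl]benzene | C#COCc1ccccc1 | intermediate
16 | 3-[3-acetyl-2,4,6-tris(benzyloxy)-5-(chloromethyl)phenyl]propanoyl chloride | CC(=O)c1c(OCc2ccccc2)c(CCl)c(OCc2ccccc2)c(CCC(=O)Cl)c1OCc1ccccc1 | intermediate (not isolated)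
17 | 3-[3-acetyl-2,4,6-tris(benzyloxy)-5-(chloromethyl)phenyl]prop-1-en-1-one (ketene) | CC(=O)c1c(OCc2ccccc2)c(CCl)c(OCc2ccccc2)c(CC=C=O)c1OCc1ccccc1 | intermediate (not isolated)
18 | 4-{[3-acetyl-2,4,6-tris(benzyloxy)-5-(chloromethyl)phenyl]methyl}-3-(benzyloxy)cyclobut-2-en-1-one, racemic | CC(=O)c1c(OCc2ccccc2)c(CCl)c(OCc2ccccc2)c(CC2C(=O)C=C2OCc2ccccc2)c1OCc1ccccc1 | intermediate
19 | (benzyloxyethynyl)magnesium bromide | Br[Mg]C#COCc1ccccc1 | intermediate (not isolated)
20 | (benzyloxyethynyl)zinc bromide | Br[Zn]C#COCc1ccccc1 | intermediate (not isolated)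
21 | 4-({3-acetyl-2,4,6-tris(benzyloxy)-5-[3-(benzyloxy)prop-2-yn-1-yl]phenyl}methyl)-3-(benzyloxy)cyclobut-2-en-1-one, racemic | CC(=O)c1c(OCc2ccccc2)c(CC#COCc2ccccc2)c(OCc2ccccc2)c(CC2C(=O)C=C2OCc2ccccc2)c1OCc1ccccc1 | intermediate
22 | 1-[2,4,6-tris(benzyloxy)-3-{[2-(benzyloxy)-4-oxocyclobut-1-en-1-yl]methyl}-5-{[2-(benzyloxy)-4-oxocyclobut-2-en-1-yl]methyl}phenyl]ethan-1-one, racemic (key-step precursor) | CC(=O)c1c(OCc2ccccc2)c(CC2=C(OCc3ccccc3)CC2=O)c(OCc2ccccc2)c(CC2C(=O)C=C2OCc2ccccc2)c1OCc1ccccc1 | intermediate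
23 | chloroacetaldehyde dimethyl acetal | COC(CCl)OC | starting material
24 | sodium methoxyacetylide | [Na]C#COC | intermediate (not isolated)
25 | 1-methoxyprop-1-yne | CC#COC | intermediate
26 | bis(vinylketene): ring B core of 22 with the ring A arm as CH2–C(=C=O)–C(OBn)=CH2 and the ring C arm as CH2–CH=C(OBn)–CH=C=O | CC(=O)c1c(OCc2ccccc2)c(CC(=C=O)C(OCc2ccccc2)=C)c(OCc2ccccc2)c(C/C=C(\OCc2ccccc2)C=C=O)c1OCc1ccccc1 | intermediate (not isolated)
27 | bis(vinylcyclobutenone): each ketene of 26 joined to 1-methoxypropyne as a 3-methoxy-2-methylcyclobut-2-en-1-one carrying the vinyl group on C4, mixture of stereoisomers | CC(=O)c1c(OCc2ccccc2)c(CC2(C(OCc3ccccc3)=C)C(OC)=C(C)C2=O)c(OCc2ccccc2)c(C/C=C(\OCc2ccccc2)C2C(OC)=C(C)C2=O)c1OCc1ccccc1 | intermediate (not isolated)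
28 | bis(dienylketene): ring A arm as CH2–C[C(OBn)=CH2]=C(OCH3)–C(CH3)=C=O, ring C arm as CH2–CH=C(OBn)–CH=C(OCH3)–C(CH3)=C=O, reactive geometric isomers | CC(=O)c1c(OCc2ccccc2)c(C/C(C(OCc2ccccc2)=C)=C(\OC)C(C)=C=O)c(OCc2ccccc2)c(C/C=C(\OCc2ccccc2)/C=C(\C(C)=C=O)OC)c1OCc1ccccc1 | intermediate (not isolated)
29 | bis(cyclohexadienone): both outer rings as cyclohexa-2,4-dien-1-ones before tautomerisation, racemic | CC(=O)c1c(OCc2ccccc2)c(CC2=C(OCc3ccccc3)CC(=O)C(C)=C2OC)c(OCc2ccccc2)c(CC2C(=O)C(C)=C(OC)C=C2OCc2ccccc2)c1OCc1ccccc1 | intermediate (not isolated)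
30 | 1-[2,4,6-tris(benzyloxy)-3-{[6-(benzyloxy)-4-hydroxy-2-methoxy-3-methylphenyl]methyl}-5-{[6-(benzyloxy)-2-hydroxy-4-methoxy-3-methylphenyl]methyl}phenyl]ethan-1-one (key-step product) | CC(=O)c1c(OCc2ccccc2)c(Cc2c(OCc3ccccc3)cc(O)c(C)c2OC)c(OCc2ccccc2)c(Cc2c(O)c(C)c(OC)cc2OCc2ccccc2)c1OCc1ccccc1 | intermediate
31 | 1-[2,4,6-tris(benzyloxy)-3-{[4,6-bis(benzyloxy)-2-methoxy-3-methylphenyl]methyl}-5-{[2,6-bis(benzyloxy)-4-methoxy-3-methylphenyl]methyl}phenyl]ethan-1-one | CC(=O)c1c(OCc2ccccc2)c(Cc2c(OCc3ccccc3)cc(OCc3ccccc3)c(C)c2OC)c(OCc2ccccc2)c(Cc2c(OCc3ccccc3)c(C)c(OC)cc2OCc2ccccc2)c1OCc1ccccc1 | intermediate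
32 | 1-[2,4,6-tris(benzyloxy)-3-{[4,6-bis(benzyloxy)-5-butanoyl-2-methoxy-3-methylphenyl]methyl}-5-{[2,6-bis(benzyloxy)-5-butanoyl-4-methoxy-3-methylphenyl]methyl}phenyl]ethan-1-one | CC(=O)c1c(OCc2ccccc2)c(Cc2c(OCc3ccccc3)c(C(=O)CCC)c(OCc3ccccc3)c(C)c2OC)c(OCc2ccccc2)c(Cc2c(OCc3ccccc3)c(C)c(OC)c(C(=O)CCC)c2OCc2ccccc2)c1OCc1ccccc1 | intermediate
33 | CNP0184345.0, 1-[3-({3-acetyl-5-[(3-butanoyl-2,6-dihydroxy-4-methoxy-5-methylphenyl)methyl]-2,4,6-trihydroxyphenyl}methyl)-2,6-dihydroxy-4-methoxy-5-methylphenyl]butan-1-one | CCCC(=O)c1c(O)c(C)c(OC)c(Cc2c(O)c(Cc3c(O)c(C)c(OC)c(C(=O)CCC)c3O)c(O)c(C(C)=O)c2O)c1O | target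

**Step count and risks**

Total step count: 15. Longest linear sequence: 12 steps (1–5, 8, 9, 10, 12–15). Steps 6 and 7 (benzyloxyacetylene) and step 11 (1-methoxypropyne) are side branches.

Steps most likely to fail:

Step 12. The two vinylketene arms of one molecule may react with each other, or with phenol already formed, faster than the alkyne traps them, so that oligomers and aryl esters form; the 4-substituted arm may also close more slowly than the 2-substituted one. The fallback builds the outer rings one at a time, so only one ketene is ever present. It sets out from 6. Saponification (LiOH, THF/H2O) should give 3-[3-acetyl-2,4,6-tris(benzyloxy)-5-formylphenyl]propanoic acid F1. Oxalyl chloride should give the acyl chloride F2, i-Pr2NEt the ketene F3, and trapping with 15 the 4-substituted cyclobutenone aldehyde F4. Heating F4 with 25 in toluene should build ring C alone and give the phenol aldehyde F5; benzylation (BnBr, Cs2CO3) gives the benzyl ether F6. NaBH4 should give the benzylic alcohol F7, and SOCl2 with 2,6-lutidine the benzylic chloride F8. Coupling of F8 with the zinc reagent 20 under the conditions of step 9 should give the ynol ether F9, and ketene gas the 2-substituted cyclobutenone F10. A second benzannulation with 25 should build ring A and give the phenol F11; benzylation of F11 gives 31, where the route is rejoined.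

Step 8. The benzylic chloride may be lost to the amine base or by ionisation while the ketene is generated, and the monosubstituted ketene may dimerise before the ynol ether traps it. The fallback separates chloride formation from the ketene step with a silyl ether. It sets out from 7, which is isolated after the borohydride reduction of 6. TBSCl and imidazole should give the silyl ether ester F12, and LiOH the silyl ether acid F13. 1-Chloro-N,N,2-trimethylprop-1-en-1-amine (neutral conditions) should give the acyl chloride F14, i-Pr2NEt the ketene F15, and 15 the cyclobutenone silyl ether F16. HF·pyridine should free the cyclobutenone alcohol F17; MsCl, 2,4,6-collidine and LiCl in DMF at 0 °C should then give 18, where the route is rejoined.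

Step 14. Acid-promoted loss of benzyl groups or cleavage of the diarylmethane bridges may compete with acylation at the two hindered positions. The fallback acylates before the phenols are capped and uses a nitrile electrophile. It sets out from 30. A Houben–Hoesch reaction (PrCN, ZnCl2, HCl, Et2O, 0 °C) should give the bis(ketiminium chloride) F18, with the butanimidoyl groups at C1 of ring A (ortho to the C2 hydroxyl of that ring) and at C5 of ring C (para to the C2 hydroxyl of that ring), the only free positions. Hydrolysis (H2O, 60 °C) should give the diketone diphenol F19. Hydrogenolysis of its five benzyl ethers (H2, Pd/C) should give the target directly, so the fallback rejoins the route at 33.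

**Further compounds**

F1 | step 12 | 3-[3-acetyl-2,4,6-tris(benzyloxy)-5-formylphenyl]propanoic acid | CC(=O)c1c(OCc2ccccc2)c(C=O)c(OCc2ccccc2)c(CCC(=O)O)c1OCc1ccccc1
F2 | step 12 | 3-[3-acetyl-2,4,6-tris(benzyloxy)-5-formylphenyl]propanoyl chloride | CC(=O)c1c(OCc2ccccc2)c(C=O)c(OCc2ccccc2)c(CCC(=O)Cl)c1OCc1ccccc1
F3 | step 12 | 3-acetyl-2,4,6-tris(benzyloxy)-5-(3-oxoprop-2-en-1-yl)benzaldehyde (ketene) | CC(=O)c1c(OCc2ccccc2)c(C=O)c(OCc2ccccc2)c(CC=C=O)c1OCc1ccccc1
F4 | step 12 | 3-acetyl-2,4,6-tris(benzyloxy)-5-{[2-(benzyloxy)-4-oxocyclobut-2-en-1-yl]methyl}benzaldehyde, racemic | CC(=O)c1c(OCc2ccccc2)c(C=O)c(OCc2ccccc2)c(CC2C(=O)C=C2OCc2ccccc2)c1OCc1ccccc1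
F5 | step 12 | 3-acetyl-2,4,6-tris(benzyloxy)-5-{[6-(benzyloxy)-2-hydroxy-4-methoxy-3-methylphenyl]methyl}benzaldehyde | CC(=O)c1c(OCc2ccccc2)c(C=O)c(OCc2ccccc2)c(Cc2c(O)c(C)c(OC)cc2OCc2ccccc2)c1OCc1ccccc1
F6 | step 12 | 3-acetyl-2,4,6-tris(benzyloxy)-5-{[2,6-bis(benzyloxy)-4-methoxy-3-methylphenyl]methyl}benzaldehyde | CC(=O)c1c(OCc2ccccc2)c(C=O)c(OCc2ccccc2)c(Cc2c(OCc3ccccc3)c(C)c(OC)cc2OCc2ccccc2)c1OCc1ccccc1
F7 | step 12 | 1-[2,4,6-tris(benzyloxy)-3-{[2,6-bis(benzyloxy)-4-methoxy-3-methylphenyl]methyl}-5-(hydroxymethyl)phenyl]ethan-1-one | CC(=O)c1c(OCc2ccccc2)c(CO)c(OCc2ccccc2)c(Cc2c(OCc3ccccc3)c(C)c(OC)cc2OCc2ccccc2)c1OCc1ccccc1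
F8 | step 12 | 1-[2,4,6-tris(benzyloxy)-3-{[2,6-bis(benzyloxy)-4-methoxy-3-methylphenyl]methyl}-5-(chloromethyl)phenyl]ethan-1-one | CC(=O)c1c(OCc2ccccc2)c(CCl)c(OCc2ccccc2)c(Cc2c(OCc3ccccc3)c(C)c(OC)cc2OCc2ccccc2)c1OCc1ccccc1
F9 | step 12 | 1-[2,4,6-tris(benzyloxy)-3-{[2,6-bis(benzyloxy)-4-methoxy-3-methylphenyl]methyl}-5-[3-(benzyloxy)prop-2-yn-1-yl]phenyl]ethan-1-one | CC(=O)c1c(OCc2ccccc2)c(CC#COCc2ccccc2)c(OCc2ccccc2)c(Cc2c(OCc3ccccc3)c(C)c(OC)cc2OCc2ccccc2)c1OCc1ccccc1
F10 | step 12 | 1-[2,4,6-tris(benzyloxy)-3-{[2,6-bis(benzyloxy)-4-methoxy-3-methylphenyl]methyl}-5-{[2-(benzyloxy)-4-oxocyclobut-1-en-1-yl]methyl}phenyl]ethan-1-one | CC(=O)c1c(OCc2ccccc2)c(CC2=C(OCc3ccccc3)CC2=O)c(OCc2ccccc2)c(Cc2c(OCc3ccccc3)c(C)c(OC)cc2OCc2ccccc2)c1OCc1ccccc1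
F11 | step 12 | 1-[2,4,6-tris(benzyloxy)-3-{[2,6-bis(benzyloxy)-4-methoxy-3-methylphenyl]methyl}-5-{[6-(benzyloxy)-4-hydroxy-2-methoxy-3-methylphenyl]methyl}phenyl]ethan-1-one | CC(=O)c1c(OCc2ccccc2)c(Cc2c(OCc3ccccc3)cc(O)c(C)c2OC)c(OCc2ccccc2)c(Cc2c(OCc3ccccc3)c(C)c(OC)cc2OCc2ccccc2)c1OCc1ccccc1
F12 | step 8 | ethyl 3-[3-acetyl-2,4,6-tris(benzyloxy)-5-({[tert-butyl(dimethyl)silyl]oxy}methyl)phenyl]propanoate | CC(=O)c1c(OCc2ccccc2)c(CO[Si](C)(C)C(C)(C)C)c(OCc2ccccc2)c(CCC(=O)OCC)c1OCc1ccccc1
F13 | step 8 | 3-[3-acetyl-2,4,6-tris(benzyloxy)-5-({[tert-butyl(dimethyl)silyl]oxy}methyl)phenyl]propanoic acid | CC(=O)c1c(OCc2ccccc2)c(CO[Si](C)(C)C(C)(C)C)c(OCc2ccccc2)c(CCC(=O)O)c1OCc1ccccc1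
F14 | step 8 | 3-[3-acetyl-2,4,6-tris(benzyloxy)-5-({[tert-butyl(dimethyl)silyl]oxy}methyl)phenyl]propanoyl chloride | CC(=O)c1c(OCc2ccccc2)c(CO[Si](C)(C)C(C)(C)C)c(OCc2ccccc2)c(CCC(=O)Cl)c1OCc1ccccc1
F15 | step 8 | 3-[3-acetyl-2,4,6-tris(benzyloxy)-5-({[tert-butyl(dimethyl)silyl]oxy}methyl)phenyl]prop-1-en-1-one (ketene) | CC(=O)c1c(OCc2ccccc2)c(CO[Si](C)(C)C(C)(C)C)c(OCc2ccccc2)c(CC=C=O)c1OCc1ccccc1
F16 | step 8 | 4-{[3-acetyl-2,4,6-tris(benzyloxy)-5-({[tert-butyl(dimethyl)silyl]oxy}methyl)phenyl]methyl}-3-(benzyloxy)cyclobut-2-en-1-one, racemic | CC(=O)c1c(OCc2ccccc2)c(CO[Si](C)(C)C(C)(C)C)c(OCc2ccccc2)c(CC2C(=O)C=C2OCc2ccccc2)c1OCc1ccccc1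
F17 | step 8 | 4-{[3-acetyl-2,4,6-tris(benzyloxy)-5-(hydroxymethyl)phenyl]methyl}-3-(benzyloxy)cyclobut-2-en-1-one, racemic | CC(=O)c1c(OCc2ccccc2)c(CO)c(OCc2ccccc2)c(CC2C(=O)C=C2OCc2ccccc2)c1OCc1ccccc1
F18 | step 14 | bis(ketiminium chloride) of F19: 30 with a butanimidoyl group, protonated on nitrogen, at C1 of ring A and at C5 of ring C | CC(=O)c1c(OCc2ccccc2)c(Cc2c(OCc3ccccc3)c(C(=[NH2+])CCC)c(O)c(C)c2OC)c(OCc2ccccc2)c(Cc2c(O)c(C)c(OC)c(C(=[NH2+])CCC)c2OCc2ccccc2)c1OCc1ccccc1.[Cl-].[Cl-]
F19 | step 14 | 1-[2,4,6-tris(benzyloxy)-3-{[6-(benzyloxy)-5-butanoyl-4-hydroxy-2-methoxy-3-methylphenyl]methyl}-5-{[6-(benzyloxy)-5-butanoyl-2-hydroxy-4-methoxy-3-methylphenyl]methyl}phenyl]ethan-1-one | CC(=O)c1c(OCc2ccccc2)c(Cc2c(OCc3ccccc3)c(C(=O)CCC)c(O)c(C)c2OC)c(OCc2ccccc2)c(Cc2c(O)c(C)c(OC)c(C(=O)CCC)c2OCc2ccccc2)c1OCc1ccccc1
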